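**Plan**

- Retrosynthesis: C7–C8 is cut first (C8 enolate plus a C1–C7 propargylic iodide). C13 is then tied back to C8, so that C8–C12 and the temporary C8–C13 bond are cut together as one carbenoid [2+1] addition. The open chain is cut at C8–C9 (acylation of diazomethane), C10–C11 (acetate aldol) and C12=C13 (Wittig).
- Enabling feature: in the cyclopentanone ring (C8–C12), C8 lies next to the C9 carbonyl and C12 carries a plain methylene, C13. A three-membered ring C8–C12–C13 fused to the cyclopentanone therefore holds the ring bond C8–C12 plus one extra bond (C8–C13) that ketone-directed electron transfer can remove again.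
- Forward: C13–C20 ester → C11–C20 enal → C9–C20 acid → C8–C20 diazoketone. Step 9 closes the cyclopentanone and the cyclopropane together, step 13 opens the cyclopropane and joins C1–C7 at C8, and hydrogenation, desilylation and enzymatic hydrolysis finish.
- Stereochemistry: C15 from Ru/(S)-BINAP hydrogenation; C11 from the (R)-HYTRA acetate aldol; C12 from C11 by face selection in the cyclopropanation; C8 from C12 by alkylation anti to the lower chain.

Key step: step 9

Assumption: atoms carry prostaglandin numbers (C1 acid carbon to C20 chain-end methyl); TBS = tert-butyldimethylsilyl and TBSO = tert-butyldimethylsilyloxy; each step ends with an ordinary aqueous work-up, and spent metal reagents are given as the simple salts present after it.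

**Step 1**
Reactants: 1 methyl 3-oxooctanoate
Product: 2 methyl (3S)-3-hydroxyoctanoate
Conditions: H2 (4 atm), RuCl2[(S)-BINAP] (0.1 mol %), MeOH, 80 °C
Reagents that add atoms: none
Why: Noyori asymmetric hydrogenation of a β-keto ester, in which the ester carbonyl chelates the divalent ruthenium centre and the (S)-BINAP ligand should direct hydride to the ketone face that gives the 3S alcohol, the future C15.

**Step 2**
Reactants: 2 methyl (3S)-3-hydroxyoctanoate
Product: 3 methyl (3S)-3-(TBSO)octanoate
Conditions: TBSCl, imidazole, DMF, rt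
Reagents that add atoms: tert-butyldimethylsilyl chloride, CC(C)(C)[Si](C)(C)Cl
Why: Imidazole-promoted silylation of a secondary alcohol is routine, and the TBS ether should survive every later step until the fluoride treatment of step 15.

**Step 3**
Reactants: 3 methyl (3S)-3-(TBSO)octanoate
Product: 4 (3S)-3-(TBSO)octanal
Conditions: i-Bu2AlH (1.05 equiv), CH2Cl2, −78 °C
Reagents that add atoms: none
Why: Partial ester reduction with i-Bu2AlH at −78 °C stops at the aluminium hemiacetal, which should release the aldehyde (C13) only on work-up and leaves the silyl ether and C15 untouched.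

**Step 4**
Reactants: 4 (3S)-3-(TBSO)octanal; 5 (triphenylphosphoranylidene)acetaldehyde
Product: 6 (2E,5S)-5-(TBSO)dec-2-enal
Conditions: toluene, 80 °C
Reagents that add atoms: none
Why: Wittig olefination with the stabilised formylmethylene ylide should form C12=C13 with E geometry and add C11 and C12 in one operation.

**Step 5**
Reactants: 6 (2E,5S)-5-(TBSO)dec-2-enal; 7 (1R)-2-hydroxy-1,2,2-triphenylethyl acetate, (R)-HYTRA
Product: 9 (1R)-2-hydroxy-1,2,2-triphenylethyl (3R,4E,7S)-3-hydroxy-7-(TBSO)dodec-4-enoate, via dilithium HYTRA enolate 8 (not isolated)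
Conditions: LiN(i-Pr)2 (2.1 equiv), THF, −78 → 0 °C; then 6, THF/2-methylbutane, −125 °C
Reagents that add atoms: none
Why: Auxiliary-controlled acetate aldol addition, in which the doubly deprotonated (R)-HYTRA should add 1,2 to the enal through a closed lithium-bridged transition state that exposes the Re face of the aldehyde, forming C10–C11 and setting C11 as R.

**Step 6**
Reactants: 9 (1R)-2-hydroxy-1,2,2-triphenylethyl (3R,4E,7S)-3-hydroxy-7-(TBSO)dodec-4-enoate
Product: 10 (3R,4E,7S)-3-hydroxy-7-(TBSO)dodec-4-enoic acid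
Conditions: LiOH, THF/MeOH/H2O, 0 °C → rt; then 1 M HCl to pH 3
Reagents that add atoms: lithium hydroxide, [Li+].[OH-]
Why: Saponification of the auxiliary ester, helped by its neighbouring tertiary hydroxyl, should free the β-hydroxy acid under conditions too mild for retro-aldol cleavage, dehydration or loss of the C15 silyl ether.

**Step 7**
Reactants: 10 (3R,4E,7S)-3-hydroxy-7-(TBSO)dodec-4-enoic acid
Product: 12 (3R,4E,7S)-3,7-bis(TBSO)dodec-4-enoic acid, via silyl ester 11 (not isolated)
Conditions: TBSCl (2.5 equiv), imidazole, DMF, rt; then K2CO3, MeOH/THF/H2O, rt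
Reagents that add atoms: tert-butyldimethylsilyl chloride, CC(C)(C)[Si](C)(C)Cl
Why: Exhaustive silylation followed by selective solvolysis of the much more labile silyl ester is the standard route to an O-silylated hydroxy acid and does not involve the C11 centre.

**Step 8**
Reactants: 12 (3R,4E,7S)-3,7-bis(TBSO)dodec-4-enoic acid
Product: 14 (4R,5E,8S)-1-diazo-4,8-bis(TBSO)tridec-5-en-2-one, via mixed carbonic anhydride 13 (not isolated)
Conditions: i-BuOCOCl, Et3N, THF, −20 °C; then CH2N2 (excess), Et2O, 0 °C → rt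
Reagents that add atoms: diazomethane, C=[N+]=[N-]
Why: Acylation of diazomethane by a mixed carbonic anhydride (first stage of an Arndt–Eistert sequence) should form C8–C9 under near-neutral conditions that do not provoke β-elimination of the 11-silyloxy group.

**Step 9**
Reactants: 14 (4R,5E,8S)-1-diazo-4,8-bis(TBSO)tridec-5-en-2-one
Product: 15 (1S,4R,5R,6R)-4-(TBSO)-6-[(2S)-2-(TBSO)heptyl]bicyclo[3.1.0]hexan-2-one
Conditions: Rh2(OAc)4 (1 mol %), CH2Cl2, rt, slow addition of 14
Reagents that add atoms: none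
Why: Loss of dinitrogen from 14 at Rh2(OAc)4, a dimer of divalent rhodium, should leave a rhodium-bound, electrophilic carbene at C8 that is transferred to the C12=C13 double bond in a single step with uneven bond formation, the reaction type being the intramolecular cyclopropanation of γ,δ-unsaturated α-diazoketones to bicyclo[3.1.0]hexan-2-ones. The cyclopentanone ring (C8–C9–C10–C11–C12) closes in the 5-exo mode, C8 bonding to C12 with C13 left outside that ring, and the cyclopropane (C8–C12–C13) closes in the same cheletropic event through C8–C13; the C9–C10–C11 tether is too short for any other ring size. C8 and C12 are set together as a cis ring fusion by the tether, and C13 takes its C14 chain exo because the E geometry is carried over stereospecifically (this centre is erased again in step 13). The sense at C12, and with it C8, is governed by C11: with C10 held over the attacked alkene face, the bulky silyloxy group is expected to take the outside position, trans to the forming three-membered ring, and not the inside position gauche to C13 and its inward hydrogen, so that C12–C13 ends anti to the 11-oxygen. The step needs this facial selectivity and also chemoselectivity for cyclopropanation over C–H insertion, oxonium ylide formation and carbene dimerisation; the first rests on the C11 silyl ether and the E-alkene, the second on the well-placed electron-rich alkene, the fact that the only C–H bond five atoms from C8 is vinylic, the hindered silyl ether oxygen and slow addition at high dilution.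

**Step 10**
Reactants: 16 hex-5-ynoic acid
Product: 18 7-hydroxyhept-5-ynoic acid, via dilithio hexynoate 17 (not isolated)
Conditions: n-BuLi (2.1 equiv), THF/HMPA, −78 → 0 °C; (CH2O)n, 0 °C → rt; then 1 M HCl
Reagents that add atoms: formaldehyde (from paraformaldehyde), C=O
Why: Double deprotonation gives the carboxylate–acetylide dianion, of which only the acetylide carbon is nucleophilic enough to add to formaldehyde, installing C7 as a propargylic alcohol.

**Step 11**
Reactants: 18 7-hydroxyhept-5-ynoic acid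
Product: 19 methyl 7-hydroxyhept-5-ynoate
Conditions: MeOH, H2SO4 (cat.), rt
Reagents that add atoms: methanol, CO
Why: Fischer esterification in a large excess of methanol should esterify the acid cleanly, the propargylic alcohol being inert to catalytic acid at room temperature.

**Step 12**
Reactants: 19 methyl 7-hydroxyhept-5-ynoate
Product: 20 methyl 7-iodohept-5-ynoate
Conditions: PPh3, I2, imidazole, CH2Cl2, 0 °C, dark
Reagents that add atoms: iodine, II
Why: Appel-type iodination converts the primary propargylic alcohol by SN2 displacement of its oxyphosphonium group by iodide, without propargyl–allenyl transposition.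

**Step 13**
Reactants: 15 (1S,4R,5R,6R)-4-(TBSO)-6-[(2S)-2-(TBSO)heptyl]bicyclo[3.1.0]hexan-2-one; 20 methyl 7-iodohept-5-ynoate
Product: 23 methyl 7-[(1R,2R,3R)-3-(TBSO)-2-[(3S)-3-(TBSO)octyl]-5-oxocyclopentyl]hept-5-ynoate, via lithium enolate 21 (not isolated), via triphenyltin enolate 22 (not isolated)
Conditions: Li (2.2 equiv), t-BuOH (1.0 equiv), NH3/THF, −78 °C; isoprene; NH3 evaporated; HMPA, Ph3SnCl (2.1 equiv), THF, −78 °C; then 20, −78 → −30 °C
Reagents that add atoms: none
Why: Dissolving-metal reductive cleavage of a conjugated cyclopropyl ketone followed by enolate alkylation, in which electron transfer to the C9 carbonyl should break the exocyclic C8–C13 bond (the one aligned with the carbonyl π system), leaving C13 as CH2 and a regiodefined C8 enolate that, as its triphenyltin enolate in HMPA, is alkylated by the propargylic iodide faster than it equilibrates, the electrophile entering anti to the C12 chain so that C8 is set R (8,12-trans).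

**Step 14**
Reactants: 23 methyl 7-[(1R,2R,3R)-3-(TBSO)-2-[(3S)-3-(TBSO)octyl]-5-oxocyclopentyl]hept-5-ynoate
Product: 24 methyl 7-[(1R,2R,3R)-3-(TBSO)-2-[(3S)-3-(TBSO)octyl]-5-oxocyclopentyl]heptanoate
Conditions: H2 (1 atm), Pd/C (10 %), EtOAc, rt
Reagents that add atoms: none
Why: Heterogeneous hydrogenation over palladium on carbon should saturate the C5–C6 alkyne completely, the ketone and silyl ethers being inert under these conditions and no other reducible group being present.

**Step 15**
Reactants: 24 methyl 7-[(1R,2R,3R)-3-(TBSO)-2-[(3S)-3-(TBSO)octyl]-5-oxocyclopentyl]heptanoate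
Product: 25 methyl 7-[(1R,2R,3R)-3-hydroxy-2-[(3S)-3-hydroxyoctyl]-5-oxocyclopentyl]heptanoate
Conditions: HF·pyridine, MeCN, 0 °C
Reagents that add atoms: none
Why: Fluoride-mediated cleavage of both silyl ethers with buffered HF·pyridine is the established mild deprotection for β-hydroxy cyclopentanones of this kind, which should not dehydrate at 0 °C.

**Step 16**
Reactants: 25 methyl 7-[(1R,2R,3R)-3-hydroxy-2-[(3S)-3-hydroxyoctyl]-5-oxocyclopentyl]heptanoate
Product: 26 13,14-dihydro-PGE1, 7-[(1R,2R,3R)-3-hydroxy-2-[(3S)-3-hydroxyoctyl]-5-oxocyclopentyl]heptanoic acid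
Conditions: porcine liver esterase, phosphate buffer (pH 7.5)/acetone, rt
Reagents that add atoms: water, O
Why: Enzymatic ester hydrolysis at neutral pH should free the C1 acid without the acid or base that would eliminate the 11-hydroxyl or epimerise C8.

**Compound list**

1 | methyl 3-oxooctanoate | CCCCCC(=O)CC(=O)OC | starting material
2 | methyl (3S)-3-hydroxyoctanoate | CCCCC[C@H](O)CC(=O)OC | intermediate
3 | methyl (3S)-3-(TBSO)octanoate | CCCCC[C@H](O[Si](C)(C)C(C)(C)C)CC(=O)OC | intermediate
4 | (3S)-3-(TBSO)octanal | CCCCC[C@H](O[Si](C)(C)C(C)(C)C)CC=O | intermediate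
5 | (triphenylphosphoranylidene)acetaldehyde | O=CC=P(c1ccccc1)(c1ccccc1)c1ccccc1 | starting material
6 | (2E,5S)-5-(TBSO)dec-2-enal | CCCCC[C@H](O[Si](C)(C)C(C)(C)C)C/C=C/C=O | intermediate
7 | (1R)-2-hydroxy-1,2,2-triphenylethyl acetate, (R)-HYTRA | CC(=O)O[C@H](c1ccccc1)C(O)(c1ccccc1)c1ccccc1 | starting material
8 | dilithium enolate of 7 (O-lithio ketene acetal and lithium tertiary alkoxide) | C=C(O[Li])O[C@H](c1ccccc1)C(O[Li])(c1ccccc1)c1ccccc1 | intermediate
9 | (1R)-2-hydroxy-1,2,2-triphenylethyl (3R,4E,7S)-3-hydroxy-7-(TBSO)dodec-4-enoate | CCCCC[C@H](O[Si](C)(C)C(C)(C)C)C/C=C/[C@H](O)CC(=O)O[C@H](c1ccccc1)C(O)(c1ccccc1)c1ccccc1 | intermediate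
10 | (3R,4E,7S)-3-hydroxy-7-(TBSO)dodec-4-enoic acid | CCCCC[C@H](O[Si](C)(C)C(C)(C)C)C/C=C/[C@H](O)CC(=O)O | intermediate
11 | tert-butyldimethylsilyl (3R,4E,7S)-3,7-bis(TBSO)dodec-4-enoate | CCCCC[C@H](O[Si](C)(C)C(C)(C)C)C/C=C/[C@H](O[Si](C)(C)C(C)(C)C)CC(=O)O[Si](C)(C)C(C)(C)C | intermediate
12 | (3R,4E,7S)-3,7-bis(TBSO)dodec-4-enoic acid | CCCCC[C@H](O[Si](C)(C)C(C)(C)C)C/C=C/[C@H](O[Si](C)(C)C(C)(C)C)CC(=O)O | intermediate
13 | (3R,4E,7S)-3,7-bis(TBSO)dodec-4-enoic isobutyl carbonic anhydride | CCCCC[C@H](O[Si](C)(C)C(C)(C)C)C/C=C/[C@H](O[Si](C)(C)C(C)(C)C)CC(=O)OC(=O)OCC(C)C | intermediate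
14 | (4R,5E,8S)-1-diazo-4,8-bis(TBSO)tridec-5-en-2-one | [N-]=[N+]=CC(=O)C[C@@H](O[Si](C)(C)C(C)(C)C)/C=C/C[C@@H](O[Si](C)(C)C(C)(C)C)CCCCC | intermediate
15 | (1S,4R,5R,6R)-4-(TBSO)-6-[(2S)-2-(TBSO)heptyl]bicyclo[3.1.0]hexan-2-one (C8, C12, C13 cyclopropane; silyloxy trans to it; heptyl chain exo) | CCCCC[C@H](O[Si](C)(C)C(C)(C)C)C[C@@H]1[C@H]2[C@H](O[Si](C)(C)C(C)(C)C)CC(=O)[C@@H]12 | intermediate
16 | hex-5-ynoic acid | C#CCCCC(=O)O | starting material
17 | lithium 6-lithiohex-5-ynoate | [Li]C#CCCCC(=O)O[Li] | intermediate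
18 | 7-hydroxyhept-5-ynoic acid | OCC#CCCCC(=O)O | intermediate
19 | methyl 7-hydroxyhept-5-ynoate | COC(=O)CCCC#CCO | intermediate
20 | methyl 7-iodohept-5-ynoate | COC(=O)CCCC#CCI | intermediate
21 | lithium (3R,4R)-4-(TBSO)-3-[(3S)-3-(TBSO)octyl]cyclopent-1-en-1-olate (C8=C9 enolate) | CCCCC[C@H](O[Si](C)(C)C(C)(C)C)CC[C@@H]1C=C(O[Li])C[C@H]1O[Si](C)(C)C(C)(C)C | intermediate
22 | O-triphenylstannyl enol ether corresponding to 21 | CCCCC[C@H](O[Si](C)(C)C(C)(C)C)CC[C@@H]1C=C(O[Sn](c2ccccc2)(c2ccccc2)c2ccccc2)C[C@H]1O[Si](C)(C)C(C)(C)C | intermediate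
23 | methyl 7-[(1R,2R,3R)-3-(TBSO)-2-[(3S)-3-(TBSO)octyl]-5-oxocyclopentyl]hept-5-ynoate | CCCCC[C@H](O[Si](C)(C)C(C)(C)C)CC[C@H]1[C@H](O[Si](C)(C)C(C)(C)C)CC(=O)[C@@H]1CC#CCCCC(=O)OC | intermediate
24 | methyl 7-[(1R,2R,3R)-3-(TBSO)-2-[(3S)-3-(TBSO)octyl]-5-oxocyclopentyl]heptanoate | CCCCC[C@H](O[Si](C)(C)C(C)(C)C)CC[C@H]1[C@H](O[Si](C)(C)C(C)(C)C)CC(=O)[C@@H]1CCCCCCC(=O)OC | intermediate
25 | methyl 7-[(1R,2R,3R)-3-hydroxy-2-[(3S)-3-hydroxyoctyl]-5-oxocyclopentyl]heptanoate | CCCCC[C@H](O)CC[C@H]1[C@H](O)CC(=O)[C@@H]1CCCCCCC(=O)OC | intermediate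
26 | 13,14-dihydro-PGE1, 7-[(1R,2R,3R)-3-hydroxy-2-[(3S)-3-hydroxyoctyl]-5-oxocyclopentyl]heptanoic acid | CCCCC[C@H](O)CC[C@H]1[C@H](O)CC(=O)[C@@H]1CCCCCCC(=O)O | target

**Count**

Total steps: 16. Longest linear sequence: 13 steps (steps 1–9 and 13–16); the C1–C7 iodide 20 takes 3 further steps (10–12).

**Steps most likely to fail**

1. Step 9. The carbenoid may add to both faces of the C12=C13 bond because the relay from the C11 silyloxy group is weak, or it may be lost to dimerisation. Fallback, setting out from 3 and returning at 21: the cyclopentanone is taken ready-made and the lower chain is added to it. Ester 3 is reduced (LiBH4, THF) to (3S)-3-(TBSO)octan-1-ol F1, which PPh3/I2/imidazole converts into tert-butyl{[(3S)-1-iodooctan-3-yl]oxy}dimethylsilane F2. Iodine–lithium exchange (t-BuLi, 2 equiv, Et2O/pentane, −78 °C) gives [3-(TBSO)octyl]lithium F3, and CuI/PBu3 turns this into the [3-(TBSO)octyl]copper tributylphosphine reagent F4. Conjugate addition of F4 to commercial (4R)-4-(TBSO)cyclopent-2-en-1-one (O=C1C=C[C@H](O[Si](C)(C)C(C)(C)C)C1), anti to its silyloxy group, should give enolate 21 directly. The tin-exchange and alkylation half of step 13 then carries 21 to 23, and steps 4 to 9 fall away.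

2. Step 13. Proton transfer between the C8 enolate and ketone already formed can move the enolate to C10, from where the 11-silyloxy group is expelled; a slow alkylation makes this worse. Fallback, setting out from 15 (through 21) and returning at 24: enolate 21 is captured at −78 °C by methyl 7-oxoheptanoate (O=CCCCCCC(=O)OC), an aldol addition that should outrun enolate equilibration, to give methyl 7-hydroxy-7-[(1S,2R,3R)-3-(TBSO)-2-[(3S)-3-(TBSO)octyl]-5-oxocyclopentyl]heptanoate F5. MsCl/DMAP forms the corresponding 7-mesylate F6, which should eliminate in the same flask to methyl (7E)-7-[(2R,3R)-3-(TBSO)-2-[(3S)-3-(TBSO)octyl]-5-oxocyclopentylidene]heptanoate F7. Radical conjugate reduction (Bu3SnH, AIBN, toluene, 80 °C) passes through the O-tributylstannyl enol F8, whose protonation on work-up should settle C8 in the more stable 8,12-trans arrangement and give 24, so that step 14 is not needed.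

3. Step 5. The auxiliary may discriminate poorly between the two faces of the aldehyde carbonyl, and the aldolate can revert during ester cleavage. Fallback, setting out from 6 and returning at 14: an allyl group serves as a masked acetonyl unit. Asymmetric allylboration of 6 with commercial B-allyldiisopinocampheylborane of the (−)-α-pinene series (Et2O, −78 °C; NaOH/H2O2 work-up), which is expected to attack the Re face, should give (4R,5E,8S)-8-(TBSO)trideca-1,5-dien-4-ol F9. Silylation (TBSCl, imidazole) gives (4R,5E,8S)-4,8-bis(TBSO)trideca-1,5-diene F10, and Wacker oxidation of the terminal alkene (PdCl2 cat., CuCl, O2, DMF/H2O) gives (4R,5E,8S)-4,8-bis(TBSO)tridec-5-en-2-one F11. Kinetic trifluoroacetylation at the methyl group (LiN(SiMe3)2, CF3CO2CH2CF3, THF, −78 °C) gives (6R,7E,10S)-6,10-bis(TBSO)-1,1,1-trifluoropentadec-7-ene-2,4-dione F12. Diazo transfer with loss of the trifluoroacetyl group (MsN3, Et3N, MeCN/H2O) returns 14 and replaces steps 5 to 8.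

**Further compounds**

F1 | step 9 | (3S)-3-(TBSO)octan-1-ol | CCCCC[C@H](O[Si](C)(C)C(C)(C)C)CCO
F2 | step 9 | tert-butyl{[(3S)-1-iodooctan-3-yl]oxy}dimethylsilane | CCCCC[C@H](O[Si](C)(C)C(C)(C)C)CCI
F3 | step 9 | [3-(TBSO)octyl]lithium, spatial arrangement of F2 | CCCCC[C@H](O[Si](C)(C)C(C)(C)C)CC[Li]
F4 | step 9 | [3-(TBSO)octyl]copper tributylphosphine complex, spatial arrangement of F2 | CCCCC[C@H](O[Si](C)(C)C(C)(C)C)CC[Cu-][P+](CCCC)(CCCC)CCCC
F5 | step 13 | methyl 7-hydroxy-7-[(1S,2R,3R)-3-(TBSO)-2-[(3S)-3-(TBSO)octyl]-5-oxocyclopentyl]heptanoate (C7 epimers) | CCCCC[C@H](O[Si](C)(C)C(C)(C)C)CC[C@H]1[C@H](O[Si](C)(C)C(C)(C)C)CC(=O)[C@@H]1C(O)CCCCCC(=O)OC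
F6 | step 13 | methyl 7-[(methylsulfonyl)oxy]-7-[(1S,2R,3R)-3-(TBSO)-2-[(3S)-3-(TBSO)octyl]-5-oxocyclopentyl]heptanoate | CCCCC[C@H](O[Si](C)(C)C(C)(C)C)CC[C@H]1[C@H](O[Si](C)(C)C(C)(C)C)CC(=O)[C@@H]1C(OS(C)(=O)=O)CCCCCC(=O)OC
F7 | step 13 | methyl (7E)-7-[(2R,3R)-3-(TBSO)-2-[(3S)-3-(TBSO)octyl]-5-oxocyclopentylidene]heptanoate | CCCCC[C@H](O[Si](C)(C)C(C)(C)C)CC[C@H]1[C@H](O[Si](C)(C)C(C)(C)C)CC(=O)/C1=C/CCCCCC(=O)OC
F8 | step 13 | O-tributylstannyl enol (C8=C9) of 24 | CCCCC[C@H](O[Si](C)(C)C(C)(C)C)CC[C@H]1[C@H](O[Si](C)(C)C(C)(C)C)CC(O[Sn](CCCC)(CCCC)CCCC)=C1CCCCCCC(=O)OC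
F9 | step 5 | (4R,5E,8S)-8-(TBSO)trideca-1,5-dien-4-ol | C=CC[C@@H](O)/C=C/C[C@@H](O[Si](C)(C)C(C)(C)C)CCCCC
F10 | step 5 | (4R,5E,8S)-4,8-bis(TBSO)trideca-1,5-diene | C=CC[C@@H](O[Si](C)(C)C(C)(C)C)/C=C/C[C@@H](O[Si](C)(C)C(C)(C)C)CCCCC
F11 | step 5 | (4R,5E,8S)-4,8-bis(TBSO)tridec-5-en-2-one | CC(=O)C[C@@H](O[Si](C)(C)C(C)(C)C)/C=C/C[C@@H](O[Si](C)(C)C(C)(C)C)CCCCC
F12 | step 5 | (6R,7E,10S)-6,10-bis(TBSO)-1,1,1-trifluoropentadec-7-ene-2,4-dione | FC(F)(F)C(=O)CC(=O)C[C@@H](O[Si](C)(C)C(C)(C)C)/C=C/C[C@@H](O[Si](C)(C)C(C)(C)C)CCCCC
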